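## Structural features

The target is a 1,2-dioxan-3-ol. The ring atoms are O1, O2, C3 (peroxyhemiketal carbon with OH and CH3), C4 (CH with CH3), C5 (CH2) and C6, a fully substituted carbon that carries O1, a methyl group and the side chain C7–C16 ending in a phenyl ring. The chain has one stereocentre, C8 (CH3). C3 and C4 are adjacent, and C4, C6 and C8 form a 1,3,5-array of methyl-bearing carbons with the configuration 3S,4R,6S,8R.

The O–O bond is fragile towards low-valent metals, hydrides, hydrogenation catalysts and carbanions. The hemiketal is in equilibrium with the open hydroperoxy ketone, so C3 is under thermodynamic control (OH axial, C3 methyl equatorial), whereas C4 can be lost through enolisation of the open form. The real difficulty is C6, an oxygen-bearing quaternary centre with no stereocentre next to it, which must stand in a defined relation to C4 and C8. Equilibration is not expected to help, because either C4 epimer of the ring has to place one carbon substituent of C6 axial.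

The feature that the key step uses is that the methyl groups on C4, C6 and C8 are all syn along the backbone C3–C9. If C3 is bonded to C8, the atoms C3–C8 become an all-cis 2,4,6-trimethylcyclohexanone with the peroxy group on the ring carbon opposite the carbonyl group. This ring is meso and has the carbon skeleton of 2,4,6-trimethylphenol, with the para carbon as C6. C9 is then the single carbon that has to be inserted between C3 and C8.

## Logic of the disconnections

**20 to 19.** No skeletal bond is cut; the C9–C10 single bond is traced back to a cis double bond. This lets C10–C16 and the phenyl ring arrive as one phosphorus ylide. The forward step must saturate a 1,2-disubstituted alkene without touching the O–O bond or the hemiketal, which points to diimide.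

**19 to 17 (through 18).** The O2–C3 bond is cut. The ring opens to a methyl ketone and a capped tertiary hydroperoxide, and C3 needs no control because the hemiketal equilibrates to the axial hydroxyl. The forward step needs an acid mild enough to leave C4, now α to a ketone, untouched.

**17 to 12 and 15 (15 from 13 and 14).** The C9=C10 double bond is cut. The lipophilic tail is removed and a C9 aldehyde remains. The forward olefination must choose the aldehyde over the ketone and must not enolise C8 or C4.

**12 to 11.** C3 and C9 are reconnected as a ring double bond. The acyclic keto aldehyde with three stereocentres becomes a 1-methylcycloheptene, so both carbonyl groups come from one alkene. The forward cleavage must leave the peroxyketal alone and should need no reductant.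

**11 to 10 to 9.** The bond between C3 and its methyl group is cut, back to an enol triflate and then to a ketone. This leaves a cycloheptanone with an unsubstituted CH2 (C9) on one side of the carbonyl group. The forward steps demand enolisation towards C9 only and a neutral methyl coupling.

**9 to 6 and 7.** The C8–C9 and C3–C9 bonds are cut and C9 is removed. The chiral cycloheptanone becomes a meso cyclohexanone, so three stereocentres become a matter of relative configuration only. The forward step must choose one of two mirror-related C–C bonds and must proceed with retention at the migrating carbon.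

**6 to 5 to 3.** No bond is cut. The relative configuration of 6 is traced to base equilibration of a diastereomer mixture, and the cap on the hydroperoxide is removed. The demand is that the all-equatorial trimethyl isomer is the stable one and that the cap is achiral and base-stable.

**3 to 2 to 1.** The four ring C–H bonds come from saturation of a dienone, and the C6–O1 bond comes from oxygenation of a phenol at its para carbon. The quaternary peroxide carbon is thus made in an achiral compound, where it poses no stereochemical problem. The demands are para-selective oxygenation and a reduction of two conjugated double bonds that spares the hydroperoxide.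

## Other disconnections considered

**Alternative 1:** aerobic three-component annulation.

- **Cut:** C4–C5, C6–O1 and O2–C3 at once.
- **Forward key step:** Mn(OAc)3 (trivalent manganese) in acetic acid under O2 oxidises 3-methylpentane-2,4-dione A2 to its α-radical. This adds to the CH2 terminus of (4R)-2,4-dimethyl-12-phenyldodec-1-ene A1. The tertiary C6 radical captures O2, and the peroxide closes on one acetyl group to give the acetyl dioxanol A3.
- **In favour:** three bonds, the ring and the hemiketal form in one step, the oxygen comes from air, and the reaction type is established. On step economy and on precedent it is better than the chosen plan.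
- **Against:** O2 capture at the planar C6 radical has no facial bias from the remote C8 centre, so C6 should form as both epimers. C4 becomes quaternary, and the extra acetyl group must be removed by a deacylation that sets C4 by protonation only. 1,1-Dialkyl alkenes and 2-substituted diketones are the weaker partners in this chemistry.
- **Comparison:** the chosen plan is longer and rests on an untested step, but it addresses C4, C6 and C8 together. The alternative leaves C6 and C4, the two hard centres, uncontrolled.

**Alternative 2:** invertive oxetane perhydrolysis, then enol ether homologation.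

- **Cut:** C3–C4, as the double bond of an enol ether; C6–O1 is made earlier by opening an oxetane.
- **Forward key step:** perhydrolysis of (2R)-2,4-dimethyl-2-[(2R)-2-methyl-10-phenyldecyl]oxetane A4 with inversion at the quaternary carbon, then capping and oxidation, gives the β-peroxy ketone A5. A Wittig reaction of A5 with (1-methoxyethylidene)triphenylphosphorane gives the enol ether A6, and acid would then unmask the ketone and close the ring.
- **In favour:** C6 is set by a stereospecific substitution at a defined centre. On this point it is better than the chosen plan, whose absolute configuration depends on a catalyst never tried on such a ketone. Every step has precedent.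
- **Against:** C4 arises by protonation of the enol ether with no controlling element, and equilibration is not expected to correct it. A basic ylide meets a ketone with a peroxy group in the β position, where enolisation can expel the peroxide. A tetrasubstituted enol ether from a ketone is a demanding olefination. A4 itself needs two stereocentres built separately.
- **Comparison:** the two plans are comparable in length and equal in the final acid closure. The alternative is better at C6 and worse at C4.

**Alternative 3:** dithiane linchpin.

- **Cut:** C5–C6.
- **Forward key step:** 2-[(2R)-2-methyl-10-phenyldecyl]-1,3-dithiane A8, lithiated with tBuLi, is alkylated by 2-[(2S)-1-iodopropan-2-yl]-2-methyl-1,3-dioxolane A9 to give the bis-alkylated dithiane A10. Both arms derive from methyl (R)-3-hydroxy-2-methylpropanoate A7.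
- **In favour:** the C–C coupling is robust, C4 and C8 come from one chiral-pool ester, and no peroxide is carried until the end. In precedent, in the source of absolute configuration and in the handling of peroxides it is better than the chosen plan.
- **Against:** C6 is a masked ketone flanked by two almost identical arms. Converting it to the methyl-bearing peroxide carbon (methyl addition, then ionising perhydrolysis or radical peroxidation) passes through planar intermediates, so C6 should form without selectivity and late. The route is expected to be clearly longer.
- **Comparison:** the chosen plan fixes C6 first, in an achiral ring, and relates the other centres to it. The alternative fixes the easy centres first and leaves the hard one open.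

Key step: step 5

Remark on the structures: the meso precursor 6 has a pseudoasymmetric C4, so its full descriptor is (2R,4s,6S); product 9 is (2R,4S,6S).
Assumption: the sense of induction of the catalyst in step 5 cannot be predicted; the route is written for the ligand antipode that makes the S-configured α-carbon of 6 migrate, both antipodes being equally accessible.
Remark: the double bond of 17, 18 and 19 is drawn Z, as expected for an unstabilised ylide; its geometry is of no consequence.

## Route

Step 1
Reactants: 1 2,4,6-trimethylphenol
Product: 2 4-hydroperoxy-2,4,6-trimethylcyclohexa-2,5-dien-1-one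
Conditions: O2, tetraphenylporphyrin (cat.), visible light, CH2Cl2, 0 °C
Reagents that add atoms: dioxygen, O=O
Why: Photooxygenation with singlet oxygen: the electron-rich phenol is attacked at its methyl-bearing para carbon and gives the para-hydroperoxy dienone, the established outcome for this phenol; the product is achiral, so the quaternary peroxide carbon is made without a stereochemical issue.

Step 2
Reactants: 2 4-hydroperoxy-2,4,6-trimethylcyclohexa-2,5-dien-1-one
Product: 3 4-hydroperoxy-2,4,6-trimethylcyclohexan-1-one (mixture of diastereomers)
Conditions: KO2CN=NCO2K (large excess, in portions), AcOH, MeOH, 0 °C → rt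
Reagents that add atoms: none
Why: Diimide reduction: concerted syn transfer of H2 to C=C leaves O–O, O–H and C=O untouched, and free hydroperoxides are standard substrates; the two conjugated but trisubstituted double bonds are slow, hence the excess, and the face of attack is immaterial because step 4 equilibrates C2 and C6.

Step 3
Reactants: 3 4-hydroperoxy-2,4,6-trimethylcyclohexan-1-one; 4 2-methoxypropene
Product: 5 4-[(2-methoxypropan-2-yl)peroxy]-2,4,6-trimethylcyclohexan-1-one (mixture of diastereomers)
Conditions: PPTS (cat.), CH2Cl2, 0 °C
Reagents that add atoms: none
Why: Acid-catalysed addition of the hydroperoxide O–H to the enol ether gives the mixed peroxyketal, which is stable to bases and enolates; the cap is achiral, so the later ketone 6 stays meso.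

Step 4
Reactants: 5 4-[(2-methoxypropan-2-yl)peroxy]-2,4,6-trimethylcyclohexan-1-one (mixture)
Product: 6 (2R,4s,6S)-4-[(2-methoxypropan-2-yl)peroxy]-2,4,6-trimethylcyclohexan-1-one (meso, three methyl groups cis)
Conditions: NaOMe (cat.), MeOH, rt; chromatography, minor isomers resubmitted
Reagents that add atoms: none
Why: Thermodynamic epimerisation through the enolate sets C2 and C6: both α-methyl groups go equatorial (cis), and double epimerisation also adjusts their relation to C4, where methyl (A about 1.7 kcal/mol) should prefer the equatorial and the peroxy oxygen (A below 1 kcal/mol, lower still opposite a carbonyl group) the axial site; the peroxide is γ to the carbonyl group, so no elimination path exists.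

Step 5
Reactants: 6 (2R,4s,6S)-4-[(2-methoxypropan-2-yl)peroxy]-2,4,6-trimethylcyclohexan-1-one; 7 (trimethylsilyl)diazomethane
Product: 9 (2R,4S,6S)-4-[(2-methoxypropan-2-yl)peroxy]-2,4,6-trimethylcycloheptan-1-one, via silyl enol ether 8 (not isolated)
Conditions: Sc(OTf)3 (10 mol %), chiral N,N′-dioxide ligand from pipecolic acid with 2,6-diisopropylanilide arms and a trimethylene linker (12 mol %, of the enantiomeric series that gives 9), 4 Å MS, CH2Cl2, −20 → 0 °C; then Bu4NF/AcOH (1:1), THF, 0 °C
Reagents that add atoms: none
Why: Proposed new method: the trivalent scandium centre of the chiral Sc(OTf)3–N,N′-dioxide complex binds the carbonyl oxygen of 6, the nucleophilic carbon of 7 adds to the carbonyl carbon to give a β-diazonio alkoxide, and the ring C–C bond antiperiplanar to the departing N2 migrates to the new carbon with retention at the migrating carbon. A 1,3-shift of silicon from carbon to oxygen (Brook rearrangement) then gives enol silane 8, which is inert to a second homologation, and buffered fluoride releases ketone 9. The closest known reaction types are the chiral Lewis acid catalysed desymmetrising ring expansion of prochiral 4-substituted cyclohexanones with diazo compounds and the Sc(OTf)3-catalysed homologation of cyclic ketones with Me3SiCHN2; enantiotopic bond selection in a meso 2,6-disubstituted ketone has no precedent. No ring is closed: the six-membered carbocycle grows to seven by insertion of C9 between C3 and C8 (target numbering), which forms the C8–C9 bond and the temporary C3–C9 bond. No lasting stereocentre is created; C4, C6 and C8, already correct relative to one another after step 4, become absolute through the choice of the migrating bond, and C8 keeps its configuration because 1,2-shifts to electron-poor carbon proceed with retention. The selectivity required is enantiotopic group selection between the C1–C2 and C1–C6 bonds of 6 (migration of the S-configured C6 is wanted), and it must come from the catalyst, which decides which face of the diazo carbon bonds to the bound ketone. The substrate relays that choice: in the adduct the hydrogen of the new carbon has to take the crowded slot between the two CH(CH3) carbons, the SiMe3 group then sits gauche to oxygen, and N2 is left antiperiplanar to one α-carbon only. The locked chair with three equatorial methyl groups and the axial peroxy group remote from the carbonyl gives the catalyst a rigid, sterically simple ketone to read.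

Step 6
Reactants: 9 (2R,4S,6S)-4-[(2-methoxypropan-2-yl)peroxy]-2,4,6-trimethylcycloheptan-1-one
Product: 10 (3S,5S,7R)-5-[(2-methoxypropan-2-yl)peroxy]-3,5,7-trimethylcyclohept-1-en-1-yl trifluoromethanesulfonate
Conditions: LDA, THF, −78 °C (9 added to the base); then 2-[N,N-bis(trifluoromethylsulfonyl)amino]-5-chloropyridine, −78 °C
Reagents that add atoms: 2-[N,N-bis(trifluoromethylsulfonyl)amino]-5-chloropyridine, FC(F)(F)S(=O)(=O)N(c1ccc(Cl)cn1)S(=O)(=O)C(F)(F)F
Why: Kinetic deprotonation by a hindered amide base takes the CH2 proton (C9) rather than the tertiary C4–H, and O-sulfonylation of the lithium enolate by the reactive pyridyl triflimide at −78 °C fixes the C3=C9 double bond; C4 is not touched and the peroxyketal tolerates amide bases at this temperature.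

Step 7
Reactants: 10 (3S,5S,7R)-5-[(2-methoxypropan-2-yl)peroxy]-3,5,7-trimethylcyclohept-1-en-1-yl trifluoromethanesulfonate
Product: 11 (3S,5S,7R)-5-[(2-methoxypropan-2-yl)peroxy]-1,3,5,7-tetramethylcyclohept-1-ene
Conditions: Me4Sn, Pd(PPh3)4 (cat.), LiCl, THF, 65 °C
Reagents that add atoms: tetramethylstannane, C[Sn](C)(C)C
Why: Stille coupling of an enol triflate: oxidative addition of zerovalent palladium to the C–OTf bond, methyl transfer from tin and reductive elimination, under neutral conditions that hindered dialkyl peroxides are known to tolerate; no stereocentre takes part.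

Step 8
Reactants: 11 (3S,5S,7R)-5-[(2-methoxypropan-2-yl)peroxy]-1,3,5,7-tetramethylcyclohept-1-ene
Product: 12 (2S,4S,6R)-4-[(2-methoxypropan-2-yl)peroxy]-2,4,6-trimethyl-7-oxooctanal
Conditions: O3, pyridine (3 equiv), CH2Cl2, −78 °C; used at once
Reagents that add atoms: ozone, [O-][O+]=O
Why: Ozonolysis of the only C=C cleaves the C3–C9 bond; pyridine diverts the carbonyl oxide so that the methyl ketone (C3) and the aldehyde (C9) are released directly with loss of O2 and no reductant meets the peroxyketal, which is itself inert to ozone; the stereocentres are untouched and only their locants change.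

Step 9
Reactants: 13 (7-bromoheptyl)benzene; 14 triphenylphosphine
Product: 15 triphenyl(7-phenylheptyl)phosphonium bromide
Conditions: MeCN, reflux
Reagents that add atoms: none
Why: SN2 quaternisation of the phosphine by a primary bromide, the standard preparation of a Wittig salt.

Step 10
Reactants: 12 (2S,4S,6R)-4-[(2-methoxypropan-2-yl)peroxy]-2,4,6-trimethyl-7-oxooctanal; 15 triphenyl(7-phenylheptyl)phosphonium bromide
Product: 17 (3R,5S,7S,8Z)-5-[(2-methoxypropan-2-yl)peroxy]-3,5,7-trimethyl-15-phenylpentadec-8-en-2-one, via phosphorus ylide 16 (not isolated)
Conditions: 15 (1.05 equiv), NaHMDS, THF, 0 °C; then 12 added at −78 °C, → 0 °C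
Reagents that add atoms: none
Why: Wittig reaction: the unstabilised ylide adds to the aldehyde far faster than to the hindered methyl ketone and gives mainly the Z alkene through the oxaphosphetane; low temperature and a near-stoichiometric amount of ylide keep enolisation of C8 and C4 low.

Step 11
Reactants: 17 (3R,5S,7S,8Z)-5-[(2-methoxypropan-2-yl)peroxy]-3,5,7-trimethyl-15-phenylpentadec-8-en-2-one
Product: 19 (3S,4R,6S)-3,4,6-trimethyl-6-[(2S,3Z)-2-methyl-10-phenyldec-3-en-1-yl]-1,2-dioxan-3-ol, via hydroperoxy ketone 18 (not isolated)
Conditions: AcOH/THF/H2O (4:2:1), rt
Reagents that add atoms: none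
Why: Mild acid hydrolyses the mixed peroxyketal, and the free hydroperoxide adds to the C3 ketone in a 6-exo-trig closure; the hemiketal is reversible, so C3 settles under thermodynamic control with OH axial (anomeric effect) and the C3 methyl equatorial next to the equatorial C4 methyl, which is the 3S configuration; the ring form also shields C4 from enolisation.

Step 12
Reactants: 19 (3S,4R,6S)-3,4,6-trimethyl-6-[(2S,3Z)-2-methyl-10-phenyldec-3-en-1-yl]-1,2-dioxan-3-ol
Product: 20 (3S,4R,6S)-3,4,6-trimethyl-6-[(2R)-2-methyl-10-phenyldecyl]-1,2-dioxan-3-ol (target)
Conditions: KO2CN=NCO2K (excess), AcOH, CH2Cl2, 0 °C → rt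
Reagents that add atoms: none
Why: Diimide reduction of a cis-1,2-disubstituted alkene, the fastest substrate class for this reagent, with the O–O bond, hemiketal and phenyl ring inert; no stereocentre is created, and C8 changes descriptor only because the ranking of its substituents changes.

## Compound list

1 | 2,4,6-trimethylphenol | Cc1cc(C)c(O)c(C)c1 | starting material
2 | 4-hydroperoxy-2,4,6-trimethylcyclohexa-2,5-dien-1-one | CC1=CC(C)(OO)C=C(C)C1=O | intermediate
3 | 4-hydroperoxy-2,4,6-trimethylcyclohexan-1-one (mixture of diastereomers) | CC1CC(C)(OO)CC(C)C1=O | intermediate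
4 | 2-methoxypropene | COC(C)=C | starting material
5 | 4-[(2-methoxypropan-2-yl)peroxy]-2,4,6-trimethylcyclohexan-1-one (mixture of diastereomers) | CC1CC(C)(OOC(C)(C)OC)CC(C)C1=O | intermediate
6 | (2R,4s,6S)-4-[(2-methoxypropan-2-yl)peroxy]-2,4,6-trimethylcyclohexan-1-one | C[C@H]1C[C@](C)(OOC(C)(C)OC)C[C@@H](C)C1=O | intermediate
7 | (trimethylsilyl)diazomethane | C[Si](C)(C)C=[N+]=[N-] | starting material
8 | trimethyl{[(3S,5S,7R)-5-[(2-methoxypropan-2-yl)peroxy]-3,5,7-trimethylcyclohept-1-en-1-yl]oxy}silane | C[C@H]1C[C@](C)(OOC(C)(C)OC)C[C@@H](C)C(O[Si](C)(C)C)=C1 | intermediate (not isolated)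
9 | (2R,4S,6S)-4-[(2-methoxypropan-2-yl)peroxy]-2,4,6-trimethylcycloheptan-1-one | C[C@H]1C[C@](C)(OOC(C)(C)OC)C[C@@H](C)C(=O)C1 | intermediate
10 | (3S,5S,7R)-5-[(2-methoxypropan-2-yl)peroxy]-3,5,7-trimethylcyclohept-1-en-1-yl trifluoromethanesulfonate | C[C@H]1C[C@](C)(OOC(C)(C)OC)C[C@@H](C)C(OS(=O)(=O)C(F)(F)F)=C1 | intermediate
11 | (3S,5S,7R)-5-[(2-methoxypropan-2-yl)peroxy]-1,3,5,7-tetramethylcyclohept-1-ene | C[C@H]1C[C@](C)(OOC(C)(C)OC)C[C@@H](C)C(C)=C1 | intermediate
12 | (2S,4S,6R)-4-[(2-methoxypropan-2-yl)peroxy]-2,4,6-trimethyl-7-oxooctanal | C[C@H](C=O)C[C@](C)(OOC(C)(C)OC)C[C@@H](C)C(C)=O | intermediate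
13 | (7-bromoheptyl)benzene | BrCCCCCCCc1ccccc1 | starting material
14 | triphenylphosphine | c1ccc(cc1)P(c1ccccc1)c1ccccc1 | starting material
15 | triphenyl(7-phenylheptyl)phosphonium bromide | [Br-].c1ccc(cc1)[P+](CCCCCCCc1ccccc1)(c1ccccc1)c1ccccc1 | intermediate
16 | triphenyl(7-phenylheptylidene)-λ5-phosphane | c1ccc(cc1)P(=CCCCCCCc1ccccc1)(c1ccccc1)c1ccccc1 | intermediate (not isolated)
17 | (3R,5S,7S,8Z)-5-[(2-methoxypropan-2-yl)peroxy]-3,5,7-trimethyl-15-phenylpentadec-8-en-2-one | C[C@H](/C=C\CCCCCCc1ccccc1)C[C@](C)(OOC(C)(C)OC)C[C@@H](C)C(C)=O | intermediate
18 | (3R,5S,7S,8Z)-5-hydroperoxy-3,5,7-trimethyl-15-phenylpentadec-8-en-2-one | C[C@H](/C=C\CCCCCCc1ccccc1)C[C@](C)(OO)C[C@@H](C)C(C)=O | intermediate (not isolated)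
19 | (3S,4R,6S)-3,4,6-trimethyl-6-[(2S,3Z)-2-methyl-10-phenyldec-3-en-1-yl]-1,2-dioxan-3-ol | C[C@H](/C=C\CCCCCCc1ccccc1)C[C@@]1(C)C[C@@H](C)[C@@](C)(O)OO1 | intermediate
20 | (3S,4R,6S)-3,4,6-trimethyl-6-[(2R)-2-methyl-10-phenyldecyl]-1,2-dioxan-3-ol | C[C@H](CCCCCCCCc1ccccc1)C[C@@]1(C)C[C@@H](C)[C@@](C)(O)OO1 | target

## Step count and least certain steps

Total step count: 12. Longest linear sequence: 11 steps (steps 1 to 8 and 10 to 12, from 1); step 9 prepares the side-chain salt.

**Step 5 (key step).** Three processes may defeat it:
- slow addition of the diazoalkane to a ketone flanked by two tertiary α-carbons inside a crowded chiral complex;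
- insufficient discrimination between the two mirror-related migrating bonds, since the catalyst class has only been shown to read a remote substituent;
- ionisation of the acid-labile peroxyketal by the Lewis acid.

The fallback uses known chemistry and replaces asymmetric catalysis by resolution. It sets out from 6 and comes back at 9. Ligand-free Sc(OTf)3 with 7 in CH2Cl2, followed by the same buffered fluoride work-up, is the established achiral homologation. From the meso ketone it gives the racemate, that is 9 together with its mirror image (2S,4R,6R)-4-[(2-methoxypropan-2-yl)peroxy]-2,4,6-trimethylcycloheptan-1-one F1. Preparative chromatography on a chiral stationary phase then delivers 9.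

**Step 2.** Incomplete saturation is the likely failure, because diimide reacts slowly with trisubstituted double bonds of the 2-methylcyclohexenone type; long exposure of the free hydroperoxide is a second concern. The fallback changes the approach: the ring is saturated before the peroxide is installed. It sets out from 1 and comes back at 3.
- O-Methylation (MeI, K2CO3, acetone) gives 2-methoxy-1,3,5-trimethylbenzene F2.
- Birch reduction (Li, NH3, tBuOH, THF) gives 1-methoxy-2,4,6-trimethylcyclohexa-1,4-diene F3.
- Mild hydrolysis of the enol ether (oxalic acid, aqueous THF) gives 2,4,6-trimethylcyclohex-3-en-1-one F4.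
- Hydroperoxysilylation catalysed by Co(acac)2 (O2, Et3SiH, 1,2-dichloroethane) places hydrogen on the ring CH and the peroxy group on the tertiary carbon, giving 2,4,6-trimethyl-4-[(triethylsilyl)peroxy]cyclohexan-1-one F5.
- Desilylation with HCl (cat.) in MeOH gives 3.

The configuration at the peroxide carbon is again immaterial because of step 4.

**Step 6.** The enolate carbon C9 may attack the proximal peroxide oxygen across the ring, a 5-exo displacement that would form an oxygen bridge; proton exchange between enolate and ketone could also scramble C4. The fallback avoids a stoichiometric metal enolate. It sets out from 6 and comes back at 10. Step 5 is run without the fluoride work-up and enol silane 8 is isolated. Its double bond is already where it is needed. CsF and N-phenylbis(trifluoromethanesulfonimide) in 1,2-dimethoxyethane at rt then convert it into 10, a known transformation in which the enolate is triflated as fast as fluoride releases it. No new compound arises.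

**Step 10.** The basic ylide may enolise the aldehyde (loss of C8) or the ketone (loss of C4). It may also trigger an aldol closure between C4 and C9 or between C8 and C3, both six-membered, or attack the ketone. The fallback postpones the ketone. It sets out from 8 (isolated as above) and comes back at 17.
- Ozonolysis of 8 (O3, CH2Cl2, −78 °C; Me2S; aqueous work-up) gives (2R,4S,6S)-4-[(2-methoxypropan-2-yl)peroxy]-2,4,6-trimethyl-7-oxoheptanoic acid F7.
- Wittig reaction with two equivalents of 16 gives (2R,4S,6S,7Z)-4-[(2-methoxypropan-2-yl)peroxy]-2,4,6-trimethyl-14-phenyltetradec-7-enoic acid F8; the carboxylate is inert to the ylide.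
- EtSH, DCC and DMAP (cat.) give S-ethyl (2R,4S,6S,7Z)-4-[(2-methoxypropan-2-yl)peroxy]-2,4,6-trimethyl-14-phenyltetradec-7-enethioate F9.
- Fukuyama coupling with MeZnI and PdCl2(PPh3)2 (cat.) in toluene gives 17.

This removes the aldol and ketone problems but not the risk at C8.

## Further compounds

F1 | step 5 | (2S,4R,6R)-4-[(2-methoxypropan-2-yl)peroxy]-2,4,6-trimethylcycloheptan-1-one | C[C@@H]1C[C@@](C)(OOC(C)(C)OC)C[C@H](C)C(=O)C1
F2 | step 2 | 2-methoxy-1,3,5-trimethylbenzene | COc1c(C)cc(C)cc1C
F3 | step 2 | 1-methoxy-2,4,6-trimethylcyclohexa-1,4-diene (racemic) | COC1=C(C)CC(C)=CC1C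
F4 | step 2 | 2,4,6-trimethylcyclohex-3-en-1-one (mixture of stereoisomers) | CC1CC(C)=CC(C)C1=O
F5 | step 2 | 2,4,6-trimethyl-4-[(triethylsilyl)peroxy]cyclohexan-1-one (mixture of diastereomers) | CC[Si](CC)(CC)OOC1(C)CC(C)C(=O)C(C)C1
F0 | step 6 | none | none
F7 | step 10 | (2R,4S,6S)-4-[(2-methoxypropan-2-yl)peroxy]-2,4,6-trimethyl-7-oxoheptanoic acid | C[C@H](C=O)C[C@](C)(OOC(C)(C)OC)C[C@@H](C)C(=O)O
F8 | step 10 | (2R,4S,6S,7Z)-4-[(2-methoxypropan-2-yl)peroxy]-2,4,6-trimethyl-14-phenyltetradec-7-enoic acid | C[C@H](/C=C\CCCCCCc1ccccc1)C[C@](C)(OOC(C)(C)OC)C[C@@H](C)C(=O)O
F9 | step 10 | S-ethyl (2R,4S,6S,7Z)-4-[(2-methoxypropan-2-yl)peroxy]-2,4,6-trimethyl-14-phenyltetradec-7-enethioate | C[C@H](/C=C\CCCCCCc1ccccc1)C[C@](C)(OOC(C)(C)OC)C[C@@H](C)C(=O)SCC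
A1 | alternative 1 | (4R)-2,4-dimethyl-12-phenyldodec-1-ene | C=C(C)C[C@H](C)CCCCCCCCc1ccccc1
A2 | alternative 1 | 3-methylpentane-2,4-dione | CC(=O)C(C)C(C)=O
A3 | alternative 1 | 1-[(6S)-3-hydroxy-3,4,6-trimethyl-6-[(2R)-2-methyl-10-phenyldecyl]-1,2-dioxan-4-yl]ethan-1-one (C3 and C4 not assigned) | CC(=O)C1(C)C[C@](C)(C[C@H](C)CCCCCCCCc2ccccc2)OOC1(C)O
A4 | alternative 2 | (2R)-2,4-dimethyl-2-[(2R)-2-methyl-10-phenyldecyl]oxetane (C4 either configuration) | CC1C[C@@](C)(C[C@H](C)CCCCCCCCc2ccccc2)O1
A5 | alternative 2 | (4S,6R)-4-[(2-methoxypropan-2-yl)peroxy]-4,6-dimethyl-14-phenyltetradecan-2-one | CC(=O)C[C@](C)(C[C@H](C)CCCCCCCCc1ccccc1)OOC(C)(C)OC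
A6 | alternative 2 | (5S,7R)-2-methoxy-5-[(2-methoxypropan-2-yl)peroxy]-3,5,7-trimethyl-15-phenylpentadec-2-ene (either alkene geometry) | COC(C)=C(C)C[C@](C)(C[C@H](C)CCCCCCCCc1ccccc1)OOC(C)(C)OC
A7 | alternative 3 | methyl (R)-3-hydroxy-2-methylpropanoate | COC(=O)[C@H](C)CO
A8 | alternative 3 | 2-[(2R)-2-methyl-10-phenyldecyl]-1,3-dithiane | S1CCCSC1C[C@H](C)CCCCCCCCc1ccccc1
A9 | alternative 3 | 2-[(2S)-1-iodopropan-2-yl]-2-methyl-1,3-dioxolane | CC1(OCCO1)[C@H](C)CI
A10 | alternative 3 | 2-[(2R)-2-(2-methyl-1,3-dioxolan-2-yl)propyl]-2-[(2R)-2-methyl-10-phenyldecyl]-1,3-dithiane | CC1(OCCO1)[C@H](C)CC2(SCCCS2)C[C@H](C)CCCCCCCCc3ccccc3
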